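**Compound numbers** (full list with SMILES after the steps): 1 phloroglucinol; 2 dihydrophloroglucinol; 3 its bis-silyl ether (not isolated); 4 the silyloxy dione; 5 the keto ester; 6 the (R)-hydroxy ester; 7 the (R)-hydroxy aldehyde; 8 the alkylidene dione (not isolated); 9 the hydroxy dione (key-step precursor); 10 its ring hemiketal (not isolated); 11 the silyloxy hexahydrochromenone (key-step product); 12 the free C7 alcohol; 13 prenyl bromide; 14 the dianion of 12 (not isolated); 15 the C6-prenylated hydroxy ketone; 16 the diketone tautomer (not isolated); 17 the target.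

## Analysis of the target

Compound 17 is a flavan, a 2-arylchroman. Ring A is a phloroglucinol-type benzene with the ring oxygen O1 on C8a, free hydroxyls on C5 and C7, a 3-methylbut-2-enyl (prenyl) group on C6 and hydrogen on C8; ring C is the dihydropyran O1–C2–C3–C4–C4a–C8a; ring B is a 3,5-dimethoxyphenyl group on C2. C2 is the only stereocentre and is R; it is benzylic and bound to O1, so no relative configuration has to be set, but the C2–O1 bond must never ionise. The sensitive parts are the very electron-rich ring A (easily oxidised, easily attacked by electrophiles), the trisubstituted prenyl alkene (lost on hydrogenation, and under acid it cyclises onto a neighbouring phenol) and the benzylic ether. The hard problem is constitutional: C6 and C8 each lie between two oxygen-bearing carbons and are activated to almost the same degree, and they compete with the phenol oxygens, so a prenyl electrophile is not expected to select C6 on a finished 5,7-dihydroxyflavan. The route rests on a change of oxidation level: if ring A is carried as a cyclohexane-1,3-dione with a carbinol at C7, closure of ring C gives the vinylogous ester O1–C8a=C4a–C5=O. In that array C6 is the α′ carbon next to the ketone and C8 is the γ carbon on the enol-ether side, so the two positions differ in kinetic acidity. One oxidation at C7 after prenylation then gives the trione level, whose enol form is the arene.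

## Retrosynthetic reasoning

**17 to 15 (no skeletal bond cut).** Ring A of 17 is the enol form of diketone 16, and 16 is the product of oxidising the C7 carbinol of 15. Stepping back to 15 turns C6 and C8 into different kinds of carbon and keeps the arene out of every earlier step. The forward reaction must oxidise a secondary alcohol next to a prenyl alkene and a vinylogous ester, and stop before the emerging phenol is attacked.

**15 to 12 and 13 (C6–C1′ of the prenyl group).** The bond is cut here because in 12 only the C6 hydrogens are α to the C5 ketone; C8 is the γ position and is not removed under kinetic control. Alkylation is planned through dianion 14, in which the C7 oxygen is an alkoxide and cannot leave. This replaces a silyl ether at C7, which would be set up for β-elimination from the C6 enolate and would cost the C7 oxygen.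

**12 to 11 (silyl ether).** The C7 silyl ether is removed between the acid step and the enolate step. It serves to keep the dione half lipophilic and to keep a free β-hydroxyl out of the acid-catalysed ring closure.

**11 to 9 (O1–C8a, ring C).** This is the key disconnection. Opening the enol ether gives a 2-alkyl-1,3-dione with a secondary benzylic alcohol three carbons away. The forward step is a cyclodehydration through hemiketal 10; the carbinol C–O bond is kept, so C2 of 11 has the configuration of the carbinol in 9. The two dione carbonyls are equivalent, so only one constitution can form.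

**9 to 7 and 4 (C4–C4a).** The bond between the side chain and the dione carbon is cut to an aldehyde and a 1,3-dione. Direct alkylation of a 1,3-dione suffers from O-alkylation, so the forward reaction is a condensation to alkylidene dione 8 followed by conjugate reduction in the same flask. No stereocentre is created.

**7 to 6 to 5 (carbinol and aldehyde).** The aldehyde comes from partial reduction of the ester of 6. The carbinol comes from asymmetric hydrogenation of the ketone of 5, which is the only step in the route that sets absolute configuration.

**4 to 3 to 2 to 1 (ring A carbons).** The silyloxy dione is phloroglucinol at the dihydro level. Partial hydrogenation of 1 gives 2, and silylation of both hydroxyls followed by hydrolysis of the labile enol silyl ether of 3 gives 4.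

## Alternatives that were turned down

**Alternative 1:** Ring C is opened at C4–C4a. The substrate would be the aryl propargyl ether 1-[(1R)-1-[3,5-bis(methoxymethoxy)-4-(3-methylbut-2-enyl)phenoxy]prop-2-yn-1-yl]-3,5-dimethoxybenzene A1. Ph3PAuNTf2 (monovalent gold) would activate the terminal alkyne, and the ortho carbon of the aryl ether would attack it in a 6-endo-dig hydroarylation to give (2R)-2-(3,5-dimethoxyphenyl)-5,7-bis(methoxymethoxy)-6-(3-methylbut-2-enyl)-2H-chromene A2.

- For it: the key step forms a C–C bond catalytically under mild conditions. The aryl half of A1 is symmetric, so both ortho carbons are equivalent and the C6/C8 question disappears. On these two points it is as strong as or stronger than the chosen route.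
- Against it: the stereocentre of A1 is benzylic, propargylic and oxygen-bearing. Installing the hindered aryloxy group there by substitution, and exposing it to a cationic gold Lewis acid, invites ionisation and propargyl Claisen rearrangement. In A2 the same centre is allylic in a 2H-chromene, which can open reversibly to an ortho-quinone methide and lose configuration. The C3=C4 alkene of A2 must then be hydrogenated without touching the prenyl alkene, and two acetals must be removed next to a prenyl group that cyclises under acid.
- Comparison: the step count is similar. The chosen route offers a stereocentre that is never allylic or ionisable, no alkene-selective hydrogenation, and no phenol protecting groups.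

**Alternative 2:** Ring A is built last by a cyclobutenone benzannulation. The bicyclic alkoxycyclobutenone (3R)-3-(3,5-dimethoxyphenyl)-2-oxabicyclo[4.2.0]oct-1(6)-en-7-one A3 would open thermally (4π) to a vinylketene. This would add to the siloxyalkyne triisopropyl[(5-methylhex-4-en-1-yn-1-yl)oxy]silane A4, and 4π opening, 6π closure and tautomerisation would give (2R)-2-(3,5-dimethoxyphenyl)-6-(3-methylbut-2-enyl)-5-(triisopropylsilyloxy)chroman-7-ol A5. The sequence forms C4a–C5 and C6–C7 and re-forms C7–C8.

- For it: the position of the prenyl group is fixed by the alkyne, and the two ring A oxygens come out differentiated. A5 is one desilylation from the target. In regiochemical certainty and in the length of the end game it is stronger than the chosen route.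
- Against it: the difficulty moves into the fragments. A3 is a strained, acid-sensitive vinylogous ester in a four-membered ring fused to the pyran, with the C2 stereocentre already in place, and no short enantioselective access to it is apparent. A4 is a moisture-sensitive ynol ether with a skipped ene-yne that can isomerise at the temperature the cascade needs.
- Comparison: counting fragment synthesis it is the longer and less certain route. The chosen route offers a key-step precursor that is three known steps from a commercial keto ester and two from phloroglucinol.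

**Alternative 3:** Ring C is opened at C2–C3 by an internal redox disconnection. The substrate would be dimethyl 2-{[2-[(3,5-dimethoxyphenyl)methoxy]-4,6-bis(2,2-dimethylpropanoyloxy)-5-(3-methylbut-2-enyl)phenyl]methylidene}propanedioate A6. Under Sc(OTf)3 (trivalent scandium) with a chiral pybox ligand, a benzylic hydride of the OCH2Ar group would shift to the alkylidene carbon, and the malonate enolate would close onto the oxocarbenium ion to give dimethyl (2S)-2-(3,5-dimethoxyphenyl)-5,7-bis(2,2-dimethylpropanoyloxy)-6-(3-methylbut-2-enyl)chroman-3,3-dicarboxylate A7. The descriptor of A7 is S only because C3 with its two ester groups outranks the aryl group; the arrangement in space is that of 17.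

- For it: C2 and a C–C bond are created in one catalytic asymmetric, redox-neutral step from an achiral substrate. No separate asymmetric reduction is needed, and on this point it is stronger than the chosen route.
- Against it: the hydride donor is poorly activated. The methoxy groups are meta to the benzylic carbon, and the ether oxygen lone pair is drained by an aryl ring bearing two acyloxy groups and the alkylidene malonate. Enantiocontrol would have to come from closure of an ion pair on a crowded pentasubstituted arene. After the key step two ester carbons at C3 must be excised over several steps, through a β-aryloxy ester that can ring-open by elimination. The substitution pattern of A6 already contains the C6/C8 decision, so that problem is moved to the starting arene and not solved.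
- Comparison: it is the longest of the four. The chosen route offers a stereocentre from a highly reliable hydrogenation and no surplus carbons.

Key step: step 6

## Route

Assumption: diones 4 and 9 are drawn as diketones although they exist largely as enols (9 also as hemiketal 10), and the ring A centres C7 and later C6 are carried as mixtures of epimers, since both are destroyed on aromatisation.

Step 1
Reactants: 1 phloroglucinol
Product: 2 5-hydroxycyclohexane-1,3-dione (dihydrophloroglucinol)
Conditions: H2 (3 atm), Rh/Al2O3 (5 wt%), NaOH (1.0 equiv), H2O, rt; then HCl to pH 3–4, 0 °C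
Reagents that add atoms: none
Why: Partial hydrogenation of a polyphenol as its monosodium salt, the same reaction type as resorcinol to cyclohexane-1,3-dione; the product sits as a vinylogous carboxylate that resists further reduction, and the cold, weakly acidic work-up should avoid dehydration to resorcinol.

Step 2
Reactants: 2 5-hydroxycyclohexane-1,3-dione
Product: 4 5-(tert-butyldimethylsilyloxy)cyclohexane-1,3-dione, via bis-silyl enone 3 (not isolated)
Conditions: TBSCl (2.3 equiv), imidazole (5 equiv), DMF, 0 °C → rt; then aq. citric acid, THF, 0 °C
Reagents that add atoms: tert-butyldimethylsilyl chloride (TBSCl), CC(C)(C)[Si](C)(C)Cl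
Why: Exhaustive O-silylation followed by selective hydrolysis; the enol silyl ether of a 1,3-dione is a vinylogous silyl ester and should be cleaved by cold dilute acid far faster than the secondary alkyl TBS ether.

Step 3
Reactants: 5 ethyl 3-(3,5-dimethoxyphenyl)-3-oxopropanoate
Product: 6 ethyl (3R)-3-(3,5-dimethoxyphenyl)-3-hydroxypropanoate
Conditions: H2 (50 atm), [RuCl(C6H6)((S)-BINAP)]Cl (0.5 mol%), EtOH, 60 °C
Reagents that add atoms: none
Why: Noyori asymmetric hydrogenation of a β-keto ester; the ester carbonyl chelates divalent ruthenium and the (S)-BINAP quadrants direct hydride to the ketone face that gives the R carbinol (the aryl group outranks the CH2CO2Et arm, so the descriptor is opposite to that of the alkyl series with the same ligand).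

Step 4
Reactants: 6 ethyl (3R)-3-(3,5-dimethoxyphenyl)-3-hydroxypropanoate
Product: 7 (3R)-3-(3,5-dimethoxyphenyl)-3-hydroxypropanal
Conditions: i-Bu2AlH (2.2 equiv), CH2Cl2, −78 °C; MeOH, then aq. potassium sodium tartrate
Reagents that add atoms: none
Why: Partial reduction of an ester with DIBAL-H at low temperature; the first equivalent forms the aluminium alkoxide of the β-hydroxyl, which chelates the tetrahedral aluminium hemiacetal until work-up, and the aldehyde is to be used at once without chromatography.

Step 5
Reactants: 7 (3R)-3-(3,5-dimethoxyphenyl)-3-hydroxypropanal; 4 5-(tert-butyldimethylsilyloxy)cyclohexane-1,3-dione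
Product: 9 2-[(3R)-3-(3,5-dimethoxyphenyl)-3-hydroxypropyl]-5-(tert-butyldimethylsilyloxy)cyclohexane-1,3-dione, via alkylidene dione 8 (not isolated)
Conditions: L-proline (20 mol%), diethyl 2,6-dimethyl-1,4-dihydropyridine-3,5-dicarboxylate (Hantzsch ester, 1.1 equiv), CH2Cl2, rt
Reagents that add atoms: none
Why: Three-component organocatalytic reductive alkylation; proline-mediated Knoevenagel condensation gives the strongly electrophilic 2-alkylidene-1,3-dione 8, which should take hydride from the Hantzsch ester at the exocyclic carbon faster than it adds a second dione or loses the δ-hydroxyl, and the carbinol centre is not involved.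

Step 6
Reactants: 9 2-[(3R)-3-(3,5-dimethoxyphenyl)-3-hydroxypropyl]-5-(tert-butyldimethylsilyloxy)cyclohexane-1,3-dione
Product: 11 (2R)-2-(3,5-dimethoxyphenyl)-7-(tert-butyldimethylsilyloxy)-2,3,4,6,7,8-hexahydrochromen-5-one (mixture of C7 epimers), via ring hemiketal 10 (not isolated)
Conditions: PPTS (10 mol%), 4 Å MS, toluene, 40 °C
Reagents that add atoms: none
Why: Acid-catalysed cyclodehydration of a 2-(3-hydroxyalkyl)cyclohexane-1,3-dione to a tetrahydrochromen-5-one, a known reaction type. The benzylic hydroxyl adds to one of the two equivalent dione carbonyls in a 6-exo-trig closure to give hemiketal 10; acid-catalysed loss of the hemiketal hydroxyl through the ring oxocarbenium ion and loss of the C4a proton then give the vinylogous ester, forming the O1–C8a bond and ring C. The carbinol C–O bond is never broken, so C2 keeps the R configuration set in step 3. C7 becomes stereogenic because the two carbonyls are now different; nothing controls it and nothing needs to, since both epimers converge on aromatisation. The step needs carbonyl addition to win over benzylic ionisation: the methoxy groups are meta to the carbinol carbon and cannot stabilise a cation there, and the weak pyridinium acid is not expected to ionise it. It also needs the silyloxy group to stay: anhydrous PPTS at this temperature should neither cleave the secondary TBS ether nor promote its β-elimination. The driving force is the conjugated vinylogous ester, with the water taken up by the sieves.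

Step 7
Reactants: 11 (2R)-2-(3,5-dimethoxyphenyl)-7-(tert-butyldimethylsilyloxy)-2,3,4,6,7,8-hexahydrochromen-5-one
Product: 12 (2R)-2-(3,5-dimethoxyphenyl)-7-hydroxy-2,3,4,6,7,8-hexahydrochromen-5-one (mixture of C7 epimers)
Conditions: HF·pyridine, THF/pyridine, 0 °C → rt
Reagents that add atoms: none
Why: Fluoride cleavage of a secondary silyl ether under buffered, weakly acidic and non-basic anhydrous conditions, so neither E1cB loss of the C7 oxygen nor hydrolysis of the vinylogous ester is expected.

Step 8
Reactants: 12 (2R)-2-(3,5-dimethoxyphenyl)-7-hydroxy-2,3,4,6,7,8-hexahydrochromen-5-one; 13 prenyl bromide (1-bromo-3-methylbut-2-ene)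
Product: 15 (2R)-2-(3,5-dimethoxyphenyl)-7-hydroxy-6-(3-methylbut-2-enyl)-2,3,4,6,7,8-hexahydrochromen-5-one (6,7-trans expected; mixture of diastereomers), via dilithium alkoxide-enolate 14 (not isolated)
Conditions: LiN(i-Pr)2 (2.2 equiv), THF, −78 °C; 13 (1.1 equiv), DMPU, −78 → −40 °C; aq. NH4Cl
Reagents that add atoms: none
Why: Stork–Danheiser kinetic α′-deprotonation of a 3-alkoxyenone, run on the pre-formed lithium alkoxide as in a Fráter–Seebach alkylation; the enolate carbon C6 should be alkylated anti to the C7 alkoxide, C8 (γ) is not deprotonated under kinetic control, and β-elimination is shut off because the leaving group would be an oxide dianion. The new C6 centre is lost on aromatisation.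

Step 9
Reactants: 15 (2R)-2-(3,5-dimethoxyphenyl)-7-hydroxy-6-(3-methylbut-2-enyl)-2,3,4,6,7,8-hexahydrochromen-5-one
Product: 17 (2R)-2-(3,5-dimethoxyphenyl)-6-(3-methylbut-2-enyl)-3,4-dihydro-2H-chromene-5,7-diol, via diketone tautomer 16 (not isolated)
Conditions: Dess–Martin periodinane (1.05 equiv), NaHCO3, CH2Cl2, 0 °C
Reagents that add atoms: none
Why: Dess–Martin oxidation of a β-hydroxy ketone to the 1,3-diketone under non-basic conditions; 16 is the keto form of a phloroglucinol mono-ether and should enolise spontaneously to aromatic ring A, with C2 untouched.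

## Compound list

1 | phloroglucinol (benzene-1,3,5-triol) | Oc1cc(O)cc(O)c1 | starting material
2 | 5-hydroxycyclohexane-1,3-dione (dihydrophloroglucinol) | O=C1CC(O)CC(=O)C1 | intermediate
3 | 3,5-bis(tert-butyldimethylsilyloxy)cyclohex-2-en-1-one (racemic) | CC(C)(C)[Si](C)(C)OC1CC(=O)C=C(O[Si](C)(C)C(C)(C)C)C1 | intermediate (not isolated)
4 | 5-(tert-butyldimethylsilyloxy)cyclohexane-1,3-dione | CC(C)(C)[Si](C)(C)OC1CC(=O)CC(=O)C1 | intermediate
5 | ethyl 3-(3,5-dimethoxyphenyl)-3-oxopropanoate | CCOC(=O)CC(=O)c1cc(OC)cc(OC)c1 | starting material
6 | ethyl (3R)-3-(3,5-dimethoxyphenyl)-3-hydroxypropanoate | COc1cc(OC)cc([C@H](O)CC(=O)OCC)c1 | intermediate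
7 | (3R)-3-(3,5-dimethoxyphenyl)-3-hydroxypropanal | COc1cc(OC)cc([C@H](O)CC=O)c1 | intermediate
8 | 2-[(3R)-3-(3,5-dimethoxyphenyl)-3-hydroxypropylidene]-5-(tert-butyldimethylsilyloxy)cyclohexane-1,3-dione | COc1cc(OC)cc([C@H](O)CC=C2C(=O)CC(O[Si](C)(C)C(C)(C)C)CC2=O)c1 | intermediate (not isolated)
9 | 2-[(3R)-3-(3,5-dimethoxyphenyl)-3-hydroxypropyl]-5-(tert-butyldimethylsilyloxy)cyclohexane-1,3-dione | COc1cc(OC)cc([C@H](O)CCC2C(=O)CC(O[Si](C)(C)C(C)(C)C)CC2=O)c1 | intermediate
10 | (2R)-2-(3,5-dimethoxyphenyl)-8a-hydroxy-7-(tert-butyldimethylsilyloxy)octahydrochromen-5-one (ring hemiketal of 9, mixture of isomers) | COc1cc(OC)cc([C@H]2CCC3C(=O)CC(O[Si](C)(C)C(C)(C)C)CC3(O)O2)c1 | intermediate (not isolated)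
11 | (2R)-2-(3,5-dimethoxyphenyl)-7-(tert-butyldimethylsilyloxy)-2,3,4,6,7,8-hexahydrochromen-5-one (C7 epimers) | COc1cc(OC)cc([C@H]2CCC3=C(CC(O[Si](C)(C)C(C)(C)C)CC3=O)O2)c1 | intermediate
12 | (2R)-2-(3,5-dimethoxyphenyl)-7-hydroxy-2,3,4,6,7,8-hexahydrochromen-5-one (C7 epimers) | COc1cc(OC)cc([C@H]2CCC3=C(CC(O)CC3=O)O2)c1 | intermediate
13 | prenyl bromide (1-bromo-3-methylbut-2-ene) | CC(C)=CCBr | starting material
14 | dilithium alkoxide-enolate of 12 (C7 alkoxide, C5–C6 enolate) | COc1cc(OC)cc([C@H]2CCC3=C(CC([O-])C=C3[O-])O2)c1.[Li+].[Li+] | intermediate (not isolated)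
15 | (2R)-2-(3,5-dimethoxyphenyl)-7-hydroxy-6-(3-methylbut-2-enyl)-2,3,4,6,7,8-hexahydrochromen-5-one (mixture of C6/C7 diastereomers) | COc1cc(OC)cc([C@H]2CCC3=C(CC(O)C(CC=C(C)C)C3=O)O2)c1 | intermediate
16 | (2R)-2-(3,5-dimethoxyphenyl)-6-(3-methylbut-2-enyl)-3,4-dihydro-2H-chromene-5,7(6H,8H)-dione | COc1cc(OC)cc([C@H]2CCC3=C(CC(=O)C(CC=C(C)C)C3=O)O2)c1 | intermediate (not isolated)
17 | (2R)-2-(3,5-dimethoxyphenyl)-6-(3-methylbut-2-enyl)-3,4-dihydro-2H-chromene-5,7-diol (CNP0147692.1) | COc1cc(OC)cc([C@H]2CCc3c(cc(O)c(CC=C(C)C)c3O)O2)c1 | target

## Step count and least certain steps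

Total: 9 steps. Longest linear sequence: 7 steps (steps 1, 2, 5, 6, 7, 8, 9 from 1, or equally steps 3, 4, 5, 6, 7, 8, 9 from 5).

**Step 6 (key step).** Acid could ionise the benzylic carbinol, which would erode the C2 configuration or give a styrene. Acid could also promote loss of the silyloxy group from the dione ring with aromatisation to a resorcinol, or the hemiketal could dehydrate incompletely. Fallback, from 9 back to 11, forming the same O1–C8a bond without acid: the enol of 9 is sulfonylated selectively (TsCl, Et3N, CH2Cl2, 0 °C; the acidic enol reacts well before the secondary alcohol) to give 2-[(3R)-3-(3,5-dimethoxyphenyl)-3-hydroxypropyl]-3-(4-methylbenzenesulfonyloxy)-5-(tert-butyldimethylsilyloxy)cyclohex-2-en-1-one F1. Mild amine base (i-Pr2NEt, cat. DMAP, MeCN, rt) then induces intramolecular addition–elimination of the hydroxyl on the β-sulfonyloxy enone, which expels sulfonate and gives 11.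

**Step 8.** The second deprotonation may be incomplete, or proton exchange between the dianion and alkylated product may lead to recovered 12 and double alkylation. The alkoxide may be O-alkylated, and on warming the enolate may equilibrate to the γ (C8) dienolate. Fallback, from 11 back to 15, changing the order of events: the silyl ether 11 is deprotonated with one equivalent of LiN(i-Pr)2 at −78 °C to the lithium enolate of 11 F2 and alkylated with 13 to give (2R)-2-(3,5-dimethoxyphenyl)-7-(tert-butyldimethylsilyloxy)-6-(3-methylbut-2-enyl)-2,3,4,6,7,8-hexahydrochromen-5-one F3. HF·pyridine then gives 15. This trades the dianion problems for the risk of silanolate β-elimination from F2, so the enolate must be kept cold and quenched early.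

**Step 9.** The phenol that forms during the reaction may be oxidised further by the remaining periodinane (oxidative dearomatisation of a phloroglucinol-type ring), or 15 may lose water before it is oxidised. Fallback, from 15 directly to 17: an Oppenauer-type transfer dehydrogenation with [Cp*IrCl2]2 (Cp* = pentamethylcyclopentadienyl; trivalent iridium) and K2CO3 in acetone. Hydride is passed to acetone, no electrophilic oxidant is present, and aromatisation of 16 makes the transfer irreversible. This fallback makes no new compound (F0).

**Step 5.** Amine catalysis may dehydrate aldehyde 7 to a cinnamaldehyde or eliminate the hydroxyl from 8 to a dienyl dione, and a second dione may add to 8 before hydride transfer. Fallback, from 6 back to 9, carrying the carbinol protected: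
- 6 is silylated (Et3SiCl, imidazole) to ethyl (3R)-3-(3,5-dimethoxyphenyl)-3-(triethylsilyloxy)propanoate F4.
- i-Bu2AlH at −78 °C gives the stable (3R)-3-(3,5-dimethoxyphenyl)-3-(triethylsilyloxy)propanal F5.
- The same proline/Hantzsch ester reaction with 4 gives 2-[(3R)-3-(3,5-dimethoxyphenyl)-3-(triethylsilyloxy)propyl]-5-(tert-butyldimethylsilyloxy)cyclohexane-1,3-dione F7, through 2-[(3R)-3-(3,5-dimethoxyphenyl)-3-(triethylsilyloxy)propylidene]-5-(tert-butyldimethylsilyloxy)cyclohexane-1,3-dione F6.
- AcOH/THF/H2O removes the triethylsilyl group selectively and gives 9, which may already begin to close to 11.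

**Step 4.** The ester may be over-reduced to the diol, or the β-hydroxy aldehyde may lose water or oligomerise during work-up. Fallback, from 6 back to 7, by full reduction and selective re-oxidation: LiBH4 in THF gives (1R)-1-(3,5-dimethoxyphenyl)propane-1,3-diol F8. The primary hydroxyl is then oxidised selectively with catalytic TEMPO and PhI(OAc)2 in CH2Cl2 to give 7.

## Further compounds

F1 | step 6 | 2-[(3R)-3-(3,5-dimethoxyphenyl)-3-hydroxypropyl]-3-(4-methylbenzenesulfonyloxy)-5-(tert-butyldimethylsilyloxy)cyclohex-2-en-1-one | COc1cc(OC)cc([C@H](O)CCC2=C(OS(=O)(=O)c3ccc(C)cc3)CC(O[Si](C)(C)C(C)(C)C)CC2=O)c1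
F2 | step 8 | lithium enolate of 11 (C5–C6 enolate) | COc1cc(OC)cc([C@H]2CCC3=C(CC(O[Si](C)(C)C(C)(C)C)C=C3[O-])O2)c1.[Li+]
F3 | step 8 | (2R)-2-(3,5-dimethoxyphenyl)-7-(tert-butyldimethylsilyloxy)-6-(3-methylbut-2-enyl)-2,3,4,6,7,8-hexahydrochromen-5-one | COc1cc(OC)cc([C@H]2CCC3=C(CC(O[Si](C)(C)C(C)(C)C)C(CC=C(C)C)C3=O)O2)c1
F0 | step 9 | none | none
F4 | step 5 | ethyl (3R)-3-(3,5-dimethoxyphenyl)-3-(triethylsilyloxy)propanoate | COc1cc(OC)cc([C@H](O[Si](CC)(CC)CC)CC(=O)OCC)c1
F5 | step 5 | (3R)-3-(3,5-dimethoxyphenyl)-3-(triethylsilyloxy)propanal | COc1cc(OC)cc([C@H](O[Si](CC)(CC)CC)CC=O)c1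
F6 | step 5 | 2-[(3R)-3-(3,5-dimethoxyphenyl)-3-(triethylsilyloxy)propylidene]-5-(tert-butyldimethylsilyloxy)cyclohexane-1,3-dione | COc1cc(OC)cc([C@H](O[Si](CC)(CC)CC)CC=C2C(=O)CC(O[Si](C)(C)C(C)(C)C)CC2=O)c1
F7 | step 5 | 2-[(3R)-3-(3,5-dimethoxyphenyl)-3-(triethylsilyloxy)propyl]-5-(tert-butyldimethylsilyloxy)cyclohexane-1,3-dione | COc1cc(OC)cc([C@H](O[Si](CC)(CC)CC)CCC2C(=O)CC(O[Si](C)(C)C(C)(C)C)CC2=O)c1
F8 | step 4 | (1R)-1-(3,5-dimethoxyphenyl)propane-1,3-diol | COc1cc(OC)cc([C@H](O)CCO)c1
A1 | alternative 1 | 1-[(1R)-1-[3,5-bis(methoxymethoxy)-4-(3-methylbut-2-enyl)phenoxy]prop-2-yn-1-yl]-3,5-dimethoxybenzene | COc1cc(OC)cc([C@@H](C#C)Oc2cc(OCOC)c(CC=C(C)C)c(OCOC)c2)c1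
A2 | alternative 1 | (2R)-2-(3,5-dimethoxyphenyl)-5,7-bis(methoxymethoxy)-6-(3-methylbut-2-enyl)-2H-chromene | COc1cc(OC)cc([C@H]2C=Cc3c(cc(OCOC)c(CC=C(C)C)c3OCOC)O2)c1
A3 | alternative 2 | (3R)-3-(3,5-dimethoxyphenyl)-2-oxabicyclo[4.2.0]oct-1(6)-en-7-one | COc1cc(OC)cc([C@H]2CCC3=C(CC3=O)O2)c1
A4 | alternative 2 | triisopropyl[(5-methylhex-4-en-1-yn-1-yl)oxy]silane | CC(C)=CCC#CO[Si](C(C)C)(C(C)C)C(C)C
A5 | alternative 2 | (2R)-2-(3,5-dimethoxyphenyl)-6-(3-methylbut-2-enyl)-5-(triisopropylsilyloxy)chroman-7-ol | COc1cc(OC)cc([C@H]2CCc3c(cc(O)c(CC=C(C)C)c3O[Si](C(C)C)(C(C)C)C(C)C)O2)c1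
A6 | alternative 3 | dimethyl 2-{[2-[(3,5-dimethoxyphenyl)methoxy]-4,6-bis(2,2-dimethylpropanoyloxy)-5-(3-methylbut-2-enyl)phenyl]methylidene}propanedioate | COC(=O)C(=Cc1c(OCc2cc(OC)cc(OC)c2)cc(OC(=O)C(C)(C)C)c(CC=C(C)C)c1OC(=O)C(C)(C)C)C(=O)OC
A7 | alternative 3 | dimethyl (2S)-2-(3,5-dimethoxyphenyl)-5,7-bis(2,2-dimethylpropanoyloxy)-6-(3-methylbut-2-enyl)chroman-3,3-dicarboxylate | COc1cc(OC)cc([C@H]2C(Cc3c(cc(OC(=O)C(C)(C)C)c(CC=C(C)C)c3OC(=O)C(C)(C)C)O2)(C(=O)OC)C(=O)OC)c1
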